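## The problem

Target 29 is 2-[5-hydroxy-3-methoxy-2-(3-methylbut-2-en-1-yl)phenyl]-7-(2-methylbut-3-en-2-yl)-1-benzofuran-4,6-diol. Its furan carries ring B at C2 (C1′ is the carbon bonded to C2, the prenyl group sits on C2′, the methyl ether on C3′, a free hydroxyl on C5′). The furan shares its C3a–C7a bond with ring A (C4–C7), which has hydroxyls at C4 and C6 and a quaternary 1,1-dimethylallyl carbon at C7. There is no stereocentre, so the difficulty is regiochemical: four aryl oxygens of which exactly one is methylated, and two isomeric five-carbon units that must each reach one particular carbon. The C7 substituent is bonded through its tertiary carbon and cannot come from alkylation with a prenyl electrophile. Its realistic source is a [3,3] shift of a prenyl ether on O6, which requires O6 to be distinguishable from O4 and O5′ at one stage. In ring B the prenyl group lies between the biaryl bond and the methyl ether, and C1′ is meta to both oxygens, so electrophilic substitution can place neither the biaryl bond nor the side chain. The trisubstituted prenyl alkene, the terminal vinyl group next to a phenol and the electron-rich resorcinol–benzofuran core exclude hydrogenolysis, strong protic or Lewis acids and oxidants from the late stages. The enabling feature is ring A itself: oxygen at C4 and C6, hydrogen at C5 and a carbon at C7, fused to the furan through C3a and C7a. This is the pattern formed when a furan-2-yl ketene (C4 and C7, with furan C3 and C2 becoming C3a and C7a) takes up an oxygen-substituted alkyne (C5 and C6), and the two oxygens then arrive chemically different.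

## Retrosynthesis

The O–CH2 bonds of two methoxymethyl acetals on O4 and O5′ are cut first, leading back to 28. Acetals are preferred over silyl ethers, which could not be told from the silyl group that the ring-forming step leaves on O6, and over benzyl ethers, whose hydrogenolysis would reduce both alkenes. 28 differs from 29 only in these two groups. The forward step must cleave them without adding solvent to the prenyl alkene or closing O6 onto the dimethylallyl group.

The C7–C(CH3)2 bond of 28 is cut by a retro-Claisen operation to the O6 prenyl ether 26. Direct C-alkylation would give the linear isomer, and a cross-coupling at C7 would need a C7 halide and branched-selective allyl transfer. The [3,3] shift inverts the allyl unit, so the quaternary carbon results from the mechanism itself. C7 is preferred over C5 because the dienone 27 formed on the way to C7 keeps the furan sextet, whereas migration to C5 would destroy it. The forward reaction asks only for heat and for O6 to be the one oxygen carrying the prenyl group.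

The O6–CH2 bond of 26 and the acetal on O4 are cut next, giving 24 and then 23. In 23 O4 is a free phenol and O6 a triisopropylsilyl ether. The order is acetal on O4, fluoride at O6 (phenoxide 25), then alkylation with 3. This works only if O5′ carries a group that is inert to fluoride, which decides the protecting group of ring B.

Ring A of 23 is taken apart at C7–C7a, C6–C7, C4–C5 and C3a–C4, giving the furyl diazomethyl ketone 14 and the silyl ynol ether 18. A classical benzofuran synthesis from a phloroglucinol derivative would have to distinguish O4 from O6 on a symmetrical ring. This cut delivers them distinct (hydroxyl from the ketene carbonyl, silyl ether from the alkyne) and removes a whole ring, four bonds and the differentiation problem in one step. The forward reaction needs a photochemical Wolff rearrangement with furyl migration, a head-to-tail ketene–alkyne cycloaddition and tolerance of the prenyl and acetal groups.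

The C–N bond of 14 is cut to the methyl ketone 12 through the trifluoroacetyl derivative 13. Diazo transfer to an activated methyl ketone is one operation, whereas the acid chloride–diazomethane route would need a furoic acid, two more steps and a hazardous reagent.

The C1′–C5(furan) bond of 12 is cut to the aryl bromide 8 and 2-acetyl-5-bromofuran 9. The acetyl group is purchased with the furan, and the electron-poor bromofuran is the better oxidative-addition partner, so ring B is the nucleophile (aryllithium 10, arylzinc 11). Direct C–H arylation of an acetylfuran with a hindered, electron-rich bromide at high temperature was judged less reliable.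

The C2′–CH2 bond of ring B is cut to the silyl ether 2 and prenyl bromide 3, with 2 coming from 3-bromo-5-methoxyphenol 1. In 1 the bromine is already meta to both oxygens and the methyl ether is already in place. The only open question is the site of deprotonation, and a bulky silyl ether leaves the position between bromine and methoxy as the only accessible one (aryllithium 4, arylcopper 5, product 6). The silyl group is then exchanged for the acetal (7, then 8), at the cost of two simple steps, because O5′ must survive the fluoride used at O6.

The O–Si bond of 18 is cut to lithium ethynolate 17, which is traced to 3-phenylisoxazole 15 through its 5-lithio derivative 16. The cycloreversion gives the unsubstituted ynolate at low temperature with benzonitrile as the only other product.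

## Roads not taken

Alternative 1: The furan C2=C3 bond is cut, leading to the aryl ester A1, in which a 2-formylphenol holding all ring A substituents is acylated by the ring B benzoic acid. Low-valent titanium (TiCl3, Zn) would couple the aldehyde carbon with the ester carbonyl carbon and close the furan to the tris-silyl ether A2. This is the most convergent plan, needs no light, and ends with a fluoride desilylation. That ending is milder than the acidic acetal cleavage of the chosen plan, and in this respect the alternative is better. Its weak points lie in A1. The aldehyde half is a pentasubstituted phloroglucinol whose three oxygens need the same differentiation as here, so the regiochemical problem is moved, not solved. The phenol to be acylated is flanked by a formyl group and a quaternary carbon. The resulting aryl ester is an activated, migration-prone acyl donor. Aldehydes under low-valent titanium tend to pinacol coupling and reduction before the sluggish ester carbonyl takes part. Against the milder ending, the chosen plan offers a ring A whose oxygens are differentiated by the ring-forming step itself.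

Alternative 2: Ring B is cut at C1′–C6′, leading to the open-chain triketone A3 attached to a complete, acetal-protected ring A. Aqueous KOH would effect aldol condensation of the terminal methyl group onto the aryl ketone and dehydration to the resorcinol A4. The route is biomimetic, needs no metal and no light, and fixes the prenyl position by C-alkylation of a 1,3-dicarbonyl compound; in cost and simplicity of reagents it is better than the chosen plan. It fails on two structural points. A4 has two free ring B hydroxyls and the target needs a methyl group only on the more hindered one next to the prenyl group, against the intrinsic selectivity. A3 is a 2-acyl-1,3-diketone that hydroxide can cleave by retro-Claisen loss of the aroyl unit or cyclise to a pyranone. Ring A, the harder half, would also have to be finished first by other means. The chosen plan buys the methyl ether with 1 and never has to distinguish the two ring B oxygens.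

Alternative 3: The same pericyclic chemistry is applied to ring B. With the numbering used here, the cut goes through C2′–C3′, C4′–C5′ and C5′–C6′ and leads to the cyclobutenone A5 and methoxyacetylene A6. Heating would give a vinylketene, [2+2] cycloaddition with A6 and 6π closure to the phenol A7. In ring B regiocontrol this road is better: methyl ether, prenyl group and free C5′ hydroxyl arrive in their places with no lithiation selectivity to secure and no protecting-group exchange, and the step is thermal. Its cost is that ring A, with the quaternary C7 substituent and two phenols, must be complete beforehand, so the O4/O6 differentiation and the Claisen step still have to be solved on a separately built benzofuran. A5 is a multistep precursor where the chosen plan needs a one-step diazo transfer, and A6 is a volatile alkyne that is not conveniently purchased. The chosen plan uses the annulation where it removes the most difficulty, on ring A, and accepts one regiochemical step (step 2) on ring B.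

Key step: step 8

Remark: Ar in the step lines stands for the 3-methoxy-5-(methoxymethoxy)-2-(3-methylbut-2-en-1-yl)phenyl group; 1, 3, 9 and 15 are taken to be purchasable.

## Steps

Step 1
Reactants: 1 3-bromo-5-methoxyphenol
Product: 2 (3-bromo-5-methoxyphenoxy)triisopropylsilane
Conditions: iPr3SiCl, imidazole, DMF, rt
Reagents that add atoms: triisopropylsilyl chloride, CC(C)[Si](Cl)(C(C)C)C(C)C
Why: Routine O-silylation of a phenol. The triisopropylsilyl ether binds lithium poorly and screens both neighbouring ring positions, which step 2 relies on.

Step 2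
Reactants: 2 (3-bromo-5-methoxyphenoxy)triisopropylsilane; 3 prenyl bromide (1-bromo-3-methylbut-2-ene)
Product: 6 [3-bromo-5-methoxy-4-(3-methylbut-2-en-1-yl)phenoxy]triisopropylsilane, via aryllithium 4 (not isolated), via arylcopper 5 (not isolated)
Conditions: LiN(iPr)2, THF, −78 °C; CuBr·SMe2, −78 °C; 3, −78 → 0 °C
Reagents that add atoms: none
Why: Directed ortho-metalation: the amide base should remove the proton between bromine and methoxy, which both acidify it, while the positions beside the bulky silyl ether are shielded. Transmetalation to monovalent copper gives an aryl metal that does not lose metal bromide and is alkylated at the primary carbon of 3 (SN2 allylation).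

Step 3
Reactants: 6 [3-bromo-5-methoxy-4-(3-methylbut-2-en-1-yl)phenoxy]triisopropylsilane
Product: 7 3-bromo-5-methoxy-4-(3-methylbut-2-en-1-yl)phenol
Conditions: Bu4NF, THF, 0 °C
Reagents that add atoms: none
Why: Fluoride cleavage of an aryl silyl ether, driven by the Si–F bond; bromide and alkene are inert. The silyl group is removed here because O5′ must later survive the fluoride used at O6.

Step 4
Reactants: 7 3-bromo-5-methoxy-4-(3-methylbut-2-en-1-yl)phenol
Product: 8 1-bromo-3-methoxy-5-(methoxymethoxy)-2-(3-methylbut-2-en-1-yl)benzene
Conditions: MeOCH2Cl, iPr2NEt, CH2Cl2, 0 °C → rt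
Reagents that add atoms: chloromethyl methyl ether, COCCl
Why: Standard O-alkylation of a phenol to the methoxymethyl acetal, which tolerates organolithium reagents, fluoride, light and heat and leaves under mild acid at the end.

Step 5
Reactants: 8 1-bromo-3-methoxy-5-(methoxymethoxy)-2-(3-methylbut-2-en-1-yl)benzene; 9 2-acetyl-5-bromofuran
Product: 12 1-(5-Ar-furan-2-yl)ethan-1-one, via aryllithium 10 (not isolated), via arylzinc chloride 11 (not isolated)
Conditions: n-BuLi, THF, −78 °C; ZnCl2, −78 → 0 °C; 9, Pd(PPh3)4 (cat.), THF, 50 °C
Reagents that add atoms: none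
Why: Bromine–lithium exchange at −78 °C outruns deprotonation, and the arylzinc formed on transmetalation does not attack or enolise the methyl ketone. Negishi cross-coupling with the electron-poor bromofuran under zerovalent palladium forms the C1′–C5(furan) bond.

Step 6
Reactants: 12 1-(5-Ar-furan-2-yl)ethan-1-one
Product: 14 2-diazo-1-(5-Ar-furan-2-yl)ethan-1-one, via trifluoroacetyl diketone 13 (not isolated)
Conditions: LiN(SiMe3)2, THF, −78 °C; CF3CO2CH2CF3; then MeSO2N3, Et3N, H2O, MeCN, rt
Reagents that add atoms: methanesulfonyl azide, CS(=O)(=O)N=[N+]=[N-]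
Why: Detrifluoroacetylative diazo transfer: the lithium enolate is trifluoroacetylated and the activated 1,3-diketone 13 undergoes Regitz-type diazo transfer with loss of the trifluoroacetyl group. It is the standard one-flask route from methyl ketones to diazomethyl ketones and leaves acetal and alkene untouched.

Step 7
Reactants: 15 3-phenylisoxazole
Product: 18 (triisopropylsiloxy)acetylene, via 5-lithioisoxazole 16 (not isolated), via lithium ethynolate 17 (not isolated)
Conditions: n-BuLi, THF, −78 → −20 °C; iPr3SiOTf, −78 → 0 °C
Reagents that add atoms: triisopropylsilyl trifluoromethanesulfonate, CC(C)[Si](OS(=O)(=O)C(F)(F)F)(C(C)C)C(C)C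
Why: C5 lithiation of a 3-substituted isoxazole triggers the known cycloreversion to a nitrile and a lithium ynolate. Ynolates are silylated on oxygen by bulky triisopropylsilyl electrophiles to give isolable silyl ynol ethers; 18 should be used soon after it is made.

Step 8
Reactants: 14 2-diazo-1-(5-Ar-furan-2-yl)ethan-1-one; 18 (triisopropylsiloxy)acetylene
Product: 23 2-Ar-6-(triisopropylsiloxy)-1-benzofuran-4-ol, via furylketene 19 (not isolated), via siloxycyclobutenone 20 (not isolated), via dienylketene 21 (not isolated), via cyclohexadienone 22 (not isolated)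
Conditions: 18 (excess), ClCH2CH2Cl, hν (300–350 nm, Pyrex), rt; then 80 °C
Reagents that add atoms: none
Why: Light expels N2 from 14 and the furan-2-yl group shifts from the carbonyl carbon to the diazo carbon (Wolff rearrangement, new C7–C7a bond) to give ketene 19. The electron-rich alkyne 18 adds to the ketene C=C in a [2+2] cycloaddition in which its nucleophilic CH terminus bonds to the ketene carbonyl carbon (C4–C5) and its oxygen-bearing carbon to the ketene α-carbon (C6–C7), giving the four-membered cyclobutenone 20. Reversible 4π electrocyclic opening of 20 gives dienylketene 21, and the isomer with the furan turned inward closes ring A by a thermal disrotatory 6π electrocyclisation of the ketene carbon onto furan C3 (C3a–C4, six-membered carbocycle), after which 22 enolises to the phenol. The closest known reaction type is the second-generation Danheiser benzannulation, in which aryl and heteroaryl diazo ketones are irradiated with alkoxy- or siloxyalkynes. No stereocentre survives, since the sp3 carbons of 20 and 22 are lost on aromatisation. The selectivities needed are the head-to-tail orientation of the [2+2] step, which the polarisation of the silyl ynol ether secures, and closure on the single free β-position of the 2,5-disubstituted furan, for which there is no alternative carbon. The prenyl alkene is remote from the ketene and far less nucleophilic than 18, and the acetal and ether groups are inert to this light and to 80 °C. O4 emerges as the free phenol and O6 as the silyl ether, which is the differentiation the end game needs.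

Step 9
Reactants: 23 2-Ar-6-(triisopropylsiloxy)-1-benzofuran-4-ol
Product: 24 [4-(methoxymethoxy)-2-Ar-1-benzofuran-6-yl]oxytriisopropylsilane
Conditions: MeOCH2Cl, iPr2NEt, CH2Cl2, 0 °C → rt
Reagents that add atoms: chloromethyl methyl ether, COCCl
Why: O-alkylation of the only free phenol; the aryl silyl ether is stable to the amine base and the alkyl chloride.

Step 10
Reactants: 24 [4-(methoxymethoxy)-2-Ar-1-benzofuran-6-yl]oxytriisopropylsilane; 3 prenyl bromide
Product: 26 4-(methoxymethoxy)-2-Ar-6-(3-methylbut-2-en-1-yloxy)-1-benzofuran, via tetrabutylammonium phenoxide 25 (not isolated)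
Conditions: Bu4NF, THF, 0 °C; then 3, rt
Reagents that add atoms: none
Why: Fluoride desilylation gives the tetrabutylammonium phenoxide, which is O-alkylated in the same flask by 3 (Williamson ether synthesis). Only O6 is free because O4 and O5′ are acetals.

Step 11
Reactants: 26 4-(methoxymethoxy)-2-Ar-6-(3-methylbut-2-en-1-yloxy)-1-benzofuran
Product: 28 4-(methoxymethoxy)-2-Ar-7-(2-methylbut-3-en-2-yl)-1-benzofuran-6-ol, via dienone 27 (not isolated)
Conditions: PhNEt2, 190 °C (sealed tube)
Reagents that add atoms: none
Why: Aromatic Claisen rearrangement: the [3,3] shift delivers the allyl unit inverted, so its tertiary carbon bonds to the ring and the quaternary centre forms without an alkylation. C7 is chosen over C5 because dienone 27 keeps the furan sextet (C3a=C7a) whereas migration to C5 would break it, and C5 is the more crowded site between two oxygens. The para carbon C3a is a ring-fusion atom, so no onward Cope shift is possible.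

Step 12
Reactants: 28 4-(methoxymethoxy)-2-Ar-7-(2-methylbut-3-en-2-yl)-1-benzofuran-6-ol
Product: 29 2-[5-hydroxy-3-methoxy-2-(3-methylbut-2-en-1-yl)phenyl]-7-(2-methylbut-3-en-2-yl)-1-benzofuran-4,6-diol
Conditions: HCl (3 M aq.), MeOH, 40 °C
Reagents that add atoms: none
Why: Acid-catalysed acetal exchange with methanol cleaves both aryl methoxymethyl ethers. Dilute acid at mild temperature is expected to spare the vinyl group (only a secondary cation is available), and the ring B prenyl group has no ortho hydroxyl to cyclise onto.

## Compound list

1 | 3-bromo-5-methoxyphenol | COc1cc(O)cc(Br)c1 | starting material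
2 | (3-bromo-5-methoxyphenoxy)tri(propan-2-yl)silane | COc1cc(O[Si](C(C)C)(C(C)C)C(C)C)cc(Br)c1 | intermediate
3 | 1-bromo-3-methylbut-2-ene (prenyl bromide) | CC(C)=CCBr | starting material
4 | [2-bromo-6-methoxy-4-(triisopropylsilyloxy)phenyl]lithium | [Li]c1c(Br)cc(O[Si](C(C)C)(C(C)C)C(C)C)cc1OC | intermediate
5 | [2-bromo-6-methoxy-4-(triisopropylsilyloxy)phenyl]copper | [Cu]c1c(Br)cc(O[Si](C(C)C)(C(C)C)C(C)C)cc1OC | intermediate
6 | [3-bromo-5-methoxy-4-(3-methylbut-2-en-1-yl)phenoxy]tri(propan-2-yl)silane | COc1cc(O[Si](C(C)C)(C(C)C)C(C)C)cc(Br)c1CC=C(C)C | intermediate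
7 | 3-bromo-5-methoxy-4-(3-methylbut-2-en-1-yl)phenol | COc1cc(O)cc(Br)c1CC=C(C)C | intermediate
8 | 1-bromo-3-methoxy-5-(methoxymethoxy)-2-(3-methylbut-2-en-1-yl)benzene | COCOc1cc(OC)c(CC=C(C)C)c(Br)c1 | intermediate
9 | 1-(5-bromofuran-2-yl)ethan-1-one (2-acetyl-5-bromofuran) | CC(=O)c1ccc(Br)o1 | starting material
10 | [3-methoxy-5-(methoxymethoxy)-2-(3-methylbut-2-en-1-yl)phenyl]lithium | [Li]c1cc(OCOC)cc(OC)c1CC=C(C)C | intermediate
11 | chloro[3-methoxy-5-(methoxymethoxy)-2-(3-methylbut-2-en-1-yl)phenyl]zinc | Cl[Zn]c1cc(OCOC)cc(OC)c1CC=C(C)C | intermediate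
12 | 1-{5-[3-methoxy-5-(methoxymethoxy)-2-(3-methylbut-2-en-1-yl)phenyl]furan-2-yl}ethan-1-one | CC(=O)c1ccc(-c2cc(OCOC)cc(OC)c2CC=C(C)C)o1 | intermediate
13 | 4,4,4-trifluoro-1-{5-[3-methoxy-5-(methoxymethoxy)-2-(3-methylbut-2-en-1-yl)phenyl]furan-2-yl}butane-1,3-dione | O=C(CC(=O)C(F)(F)F)c1ccc(-c2cc(OCOC)cc(OC)c2CC=C(C)C)o1 | intermediate
14 | 2-diazo-1-{5-[3-methoxy-5-(methoxymethoxy)-2-(3-methylbut-2-en-1-yl)phenyl]furan-2-yl}ethan-1-one | [N-]=[N+]=CC(=O)c1ccc(-c2cc(OCOC)cc(OC)c2CC=C(C)C)o1 | intermediate
15 | 3-phenyl-1,2-oxazole (3-phenylisoxazole) | c1ccc(-c2ccon2)cc1 | starting material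
16 | (3-phenyl-1,2-oxazol-5-yl)lithium | [Li]c1cc(-c2ccccc2)no1 | intermediate
17 | lithium ethynolate | [Li+].[O-]C#C | intermediate
18 | (ethynyloxy)tri(propan-2-yl)silane, (triisopropylsiloxy)acetylene | C#CO[Si](C(C)C)(C(C)C)C(C)C | intermediate
19 | 2-{5-[3-methoxy-5-(methoxymethoxy)-2-(3-methylbut-2-en-1-yl)phenyl]furan-2-yl}ethen-1-one (furan-2-ylketene) | O=C=Cc1ccc(-c2cc(OCOC)cc(OC)c2CC=C(C)C)o1 | intermediate
20 | 4-{5-[3-methoxy-5-(methoxymethoxy)-2-(3-methylbut-2-en-1-yl)phenyl]furan-2-yl}-3-(triisopropylsilyloxy)cyclobut-2-en-1-one (racemic) | O=C1C=C(O[Si](C(C)C)(C(C)C)C(C)C)C1c1ccc(-c2cc(OCOC)cc(OC)c2CC=C(C)C)o1 | intermediate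
21 | (3E)-4-{5-[3-methoxy-5-(methoxymethoxy)-2-(3-methylbut-2-en-1-yl)phenyl]furan-2-yl}-3-(triisopropylsilyloxy)buta-1,3-dien-1-one | O=C=C/C(O[Si](C(C)C)(C(C)C)C(C)C)=C\c1ccc(-c2cc(OCOC)cc(OC)c2CC=C(C)C)o1 | intermediate
22 | 2-[3-methoxy-5-(methoxymethoxy)-2-(3-methylbut-2-en-1-yl)phenyl]-6-(triisopropylsilyloxy)-3aH-1-benzofuran-4-one (racemic) | O=C1C=C(O[Si](C(C)C)(C(C)C)C(C)C)C=C2OC(-c3cc(OCOC)cc(OC)c3CC=C(C)C)=CC12 | intermediate
23 | 2-[3-methoxy-5-(methoxymethoxy)-2-(3-methylbut-2-en-1-yl)phenyl]-6-(triisopropylsilyloxy)-1-benzofuran-4-ol | Oc1cc(O[Si](C(C)C)(C(C)C)C(C)C)cc2oc(-c3cc(OCOC)cc(OC)c3CC=C(C)C)cc12 | intermediate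
24 | {4-(methoxymethoxy)-2-[3-methoxy-5-(methoxymethoxy)-2-(3-methylbut-2-en-1-yl)phenyl]-1-benzofuran-6-yl}oxytri(propan-2-yl)silane | COCOc1cc(O[Si](C(C)C)(C(C)C)C(C)C)cc2oc(-c3cc(OCOC)cc(OC)c3CC=C(C)C)cc12 | intermediate
25 | tetrabutylammonium 4-(methoxymethoxy)-2-[3-methoxy-5-(methoxymethoxy)-2-(3-methylbut-2-en-1-yl)phenyl]-1-benzofuran-6-olate | CCCC[N+](CCCC)(CCCC)CCCC.[O-]c1cc(OCOC)c2cc(-c3cc(OCOC)cc(OC)c3CC=C(C)C)oc2c1 | intermediate
26 | 4-(methoxymethoxy)-2-[3-methoxy-5-(methoxymethoxy)-2-(3-methylbut-2-en-1-yl)phenyl]-6-[(3-methylbut-2-en-1-yl)oxy]-1-benzofuran | CC(C)=CCOc1cc(OCOC)c2cc(-c3cc(OCOC)cc(OC)c3CC=C(C)C)oc2c1 | intermediate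
27 | 4-(methoxymethoxy)-2-[3-methoxy-5-(methoxymethoxy)-2-(3-methylbut-2-en-1-yl)phenyl]-7-(2-methylbut-3-en-2-yl)-7H-1-benzofuran-6-one (racemic) | C=CC(C)(C)C1C(=O)C=C(OCOC)c2cc(-c3cc(OCOC)cc(OC)c3CC=C(C)C)oc12 | intermediate
28 | 4-(methoxymethoxy)-2-[3-methoxy-5-(methoxymethoxy)-2-(3-methylbut-2-en-1-yl)phenyl]-7-(2-methylbut-3-en-2-yl)-1-benzofuran-6-ol | C=CC(C)(C)c1c(O)cc(OCOC)c2cc(-c3cc(OCOC)cc(OC)c3CC=C(C)C)oc12 | intermediate
29 | 2-[5-hydroxy-3-methoxy-2-(3-methylbut-2-en-1-yl)phenyl]-7-(2-methylbut-3-en-2-yl)-1-benzofuran-4,6-diol (CNP0169501.0) | C=CC(C)(C)c1c(O)cc(O)c2cc(-c3cc(O)cc(OC)c3CC=C(C)C)oc12 | target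

## Step count and risks

Total: 12 steps. Longest linear sequence: 11 steps (steps 1–6 and 8–12, from 1 to 29); step 7 is a one-step side branch.

Step 8 (key step). Most likely to go wrong: secondary photochemistry of the light-absorbing arylfuran and 2-arylbenzofuran chromophores during long irradiation, and acylation of the new C4 phenol by ketene intermediates, both of which would erode the mass balance. Fallback, setting out from 14 and returning at 23: the ketene is made in the dark. Silver-catalysed Wolff rearrangement of 14 in aqueous THF (PhCO2Ag, Et3N) should give the (5-Ar-furan-2-yl)acetic acid F1. 1-Chloro-N,N,2-trimethylprop-1-en-1-amine would convert it under neutral conditions into the acid chloride F2. Slow addition of Et3N to F2 and 18 in toluene at 80 °C would generate 19 by dehydrochlorination, which enters the same [2+2], 4π and 6π sequence to 23. Ketenes made this way are known to combine with silyl ynol ethers.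

Step 2. Most likely to go wrong: attack of the doubly ortho-substituted aryl metal at the tertiary end of the prenyl electrophile (allylic transposition), or alkylation so slow that the ortho-bromo aryl metal loses metal bromide to an aryne. Fallback, setting out from 2 and returning at 6: the arylcopper 5 is quenched with allyl bromide, which has no regiochemical ambiguity and reacts at −78 °C, to give the allyl arene F3. Olefin cross-metathesis with 2-methylbut-2-ene (second-generation Grubbs catalyst RuCl2(=CHPh)(H2IMes)(PCy3), CH2Cl2, 40 °C) then converts allyl into prenyl and gives 6.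

Step 11. Most likely to go wrong: at the temperature the rearrangement needs, hydrogen transfer from the freed C6 hydroxyl to the new vinyl group (abnormal Claisen rearrangement), ring closure of the phenol onto the alkene, or thermal loss of the prenyl group. Fallback, setting out from 26 and returning at 28: the rearrangement is run in PhNEt2 with butanoic anhydride, so the phenol is acylated as it forms and cannot react further, giving the butanoate F4. K2CO3 in MeOH at rt then cleaves the ester to 28.

Step 12. Most likely to go wrong: addition of methanol or water to the protonated prenyl alkene of ring B, or acid-induced closure of the C6 hydroxyl onto the dimethylallyl group, competing with acetal cleavage. Fallback, setting out from 28 and returning at 29: the acetals are exchanged for silyl groups without protic acid. Et3SiOTf with 2,2′-bipyridyl in MeCN at 0 °C converts aryl methoxymethyl ethers into aryl silyl ethers under buffered conditions and should silylate O6 as well, giving the tris(triethylsilyl) ether F5. Bu4NF in THF at 0 °C then frees the three phenols to give 29.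

## Further compounds

F1 | step 8 | 2-{5-[3-methoxy-5-(methoxymethoxy)-2-(3-methylbut-2-en-1-yl)phenyl]furan-2-yl}acetic acid | OC(=O)Cc1ccc(-c2cc(OCOC)cc(OC)c2CC=C(C)C)o1
F2 | step 8 | 2-{5-[3-methoxy-5-(methoxymethoxy)-2-(3-methylbut-2-en-1-yl)phenyl]furan-2-yl}acetyl chloride | ClC(=O)Cc1ccc(-c2cc(OCOC)cc(OC)c2CC=C(C)C)o1
F3 | step 2 | [3-bromo-5-methoxy-4-(prop-2-en-1-yl)phenoxy]tri(propan-2-yl)silane | C=CCc1c(Br)cc(O[Si](C(C)C)(C(C)C)C(C)C)cc1OC
F4 | step 11 | 4-(methoxymethoxy)-2-[3-methoxy-5-(methoxymethoxy)-2-(3-methylbut-2-en-1-yl)phenyl]-7-(2-methylbut-3-en-2-yl)-1-benzofuran-6-yl butanoate | CCCC(=O)Oc1cc(OCOC)c2cc(-c3cc(OCOC)cc(OC)c3CC=C(C)C)oc2c1C(C)(C)C=C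
F5 | step 12 | 2-[3-methoxy-2-(3-methylbut-2-en-1-yl)-5-(triethylsilyloxy)phenyl]-7-(2-methylbut-3-en-2-yl)-4,6-bis(triethylsilyloxy)-1-benzofuran | C=CC(C)(C)c1c(O[Si](CC)(CC)CC)cc(O[Si](CC)(CC)CC)c2cc(-c3cc(O[Si](CC)(CC)CC)cc(OC)c3CC=C(C)C)oc12
A1 | alternative 1 | 3,5-bis(tert-butyldimethylsilyloxy)-2-formyl-6-(2-methylbut-3-en-2-yl)phenyl 5-(tert-butyldimethylsilyloxy)-3-methoxy-2-(3-methylbut-2-en-1-yl)benzoate | O=Cc1c(O[Si](C)(C)C(C)(C)C)cc(O[Si](C)(C)C(C)(C)C)c(C(C)(C)C=C)c1OC(=O)c1cc(O[Si](C)(C)C(C)(C)C)cc(OC)c1CC=C(C)C
A2 | alternative 1 | 4,6-bis(tert-butyldimethylsilyloxy)-2-[5-(tert-butyldimethylsilyloxy)-3-methoxy-2-(3-methylbut-2-en-1-yl)phenyl]-7-(2-methylbut-3-en-2-yl)-1-benzofuran | C=CC(C)(C)c1c(O[Si](C)(C)C(C)(C)C)cc(O[Si](C)(C)C(C)(C)C)c2cc(-c3cc(O[Si](C)(C)C(C)(C)C)cc(OC)c3CC=C(C)C)oc12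
A3 | alternative 2 | 1-[4,6-bis(methoxymethoxy)-7-(2-methylbut-3-en-2-yl)-1-benzofuran-2-yl]-2-(3-methylbut-2-en-1-yl)hexane-1,3,5-trione (racemic) | CC(=O)CC(=O)C(CC=C(C)C)C(=O)c1cc2c(OCOC)cc(OCOC)c(C(C)(C)C=C)c2o1
A4 | alternative 2 | 5-[4,6-bis(methoxymethoxy)-7-(2-methylbut-3-en-2-yl)-1-benzofuran-2-yl]-4-(3-methylbut-2-en-1-yl)benzene-1,3-diol | C=CC(C)(C)c1c(OCOC)cc(OCOC)c2cc(-c3cc(O)cc(O)c3CC=C(C)C)oc12
A5 | alternative 3 | 3-[4,6-bis(tert-butyldimethylsilyloxy)-7-(2-methylbut-3-en-2-yl)-1-benzofuran-2-yl]-2-(3-methylbut-2-en-1-yl)cyclobut-2-en-1-one | O=C1CC(c2cc3c(O[Si](C)(C)C(C)(C)C)cc(O[Si](C)(C)C(C)(C)C)c(C(C)(C)C=C)c3o2)=C1CC=C(C)C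
A6 | alternative 3 | methoxyethyne (methoxyacetylene) | COC#C
A7 | alternative 3 | 3-[4,6-bis(tert-butyldimethylsilyloxy)-7-(2-methylbut-3-en-2-yl)-1-benzofuran-2-yl]-5-methoxy-4-(3-methylbut-2-en-1-yl)phenol | C=CC(C)(C)c1c(O[Si](C)(C)C(C)(C)C)cc(O[Si](C)(C)C(C)(C)C)c2cc(-c3cc(O)cc(OC)c3CC=C(C)C)oc12
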